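**Plan**
- Retrosynthesis: the central C(sp2)–C(sp2) bond of the tetraene is cut first (two identical halves), then the ring–vinyl bond, the epoxide, the side-chain C=CMe2 bond, and last, in one stroke, the two ring bonds quaternary C–CH= and CH2–CH(O) of the cyclohexene.
- Enabling feature: in each ring the carbinol oxygen on C1 is cis to the side chain on the neighbouring quaternary C2. Oxygen and the third chain carbon can therefore be tied into a six-membered cyclic enol ether (a 2-ethoxy-5-methyl-3,4-dihydro-2H-pyran) whose C5=C6 bond is the C2–C1 unit. The other ring carbons, C3=C4(–C)–C5–C6, map onto C6–C5–C4–C3 of 5-bromo-2-pyrone, with CO2 as a traceless bridge.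
- Forward order: hetero-Diels–Alder (pyran acetal), pyrone Diels–Alder with CO2 loss (carbocycle), diimide reduction, acetal hydrolysis and Wittig reaction (pyran opened to the homoprenyl chain), Shi epoxidation, Stille coupling, oxidative homocoupling (tetraene).
- Stereochemistry: the acetal carbon is set by a chiral chromium catalyst and relays its sense to the quaternary and carbinol carbons (addition anti to the pseudoaxial ethoxy group, cis by ring constraint). The epoxide is set by the Shi ketone, and both E double bonds come from the E-distannylethene.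

Key step: step 2

Assumption: 5-bromo-2H-pyran-2-one, (E)-1,2-bis(tributylstannyl)ethene and the D-fructose-derived epoxidation ketone are taken as purchasable.

Step 1
Reactants: 1 methacrolein (2-methylprop-2-enal); 2 ethyl vinyl ether
Product: 3 (2S)-2-ethoxy-5-methyl-3,4-dihydro-2H-pyran
Conditions: CrCl(L) (5 mol %; L = tridentate Schiff-base dianion from 3-(1-adamantyl)-2-hydroxy-5-methylbenzaldehyde and cis-1-aminoindan-2-ol, the antipode that gives the 2S acetal), 4 Å molecular sieves, neat 2 (5 equiv), rt
Reagents that add atoms: none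
Why: Inverse-electron-demand hetero-Diels–Alder reaction of the enal (as a 1-oxadiene) with the vinyl ether under a chiral chromium Lewis acid, which should set the acetal carbon, the only stereocentre, as S.

Step 2
Reactants: 3 (2S)-2-ethoxy-5-methyl-3,4-dihydro-2H-pyran (2.5 equiv); 4 bromopyrone (5-bromo-2H-pyran-2-one)
Product: 6 (2S,4aS,8aR)-6-bromo-2-ethoxy-4a-methyl-3,4,4a,8a-tetrahydro-2H-chromene, via bridged lactone cycloadduct 5 (not isolated)
Conditions: BHT (2 mol %), K2CO3 (0.1 equiv), o-xylene, sealed tube, 110 °C, then 145 °C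
Reagents that add atoms: none
Why: The electron-poor 2-pyrone 4 and the electron-rich enol ether of 3 combine in an inverse-electron-demand Diels–Alder reaction (closest known type: cycloadditions of bromo-2-pyrones and coumalates with vinyl ethers), and the strained 2-oxabicyclo[2.2.2]octenone 5 then loses CO2 by a retro-[4+2] reaction, which leaves the C5=C6 double bond exactly where the target has it. The carbocycle is closed by a concerted, suprafacial [4+2] cycloaddition across C6 and C3 of the pyrone; no other ring is formed. Regiochemistry follows the polarity of both partners: the nucleophilic, methyl-bearing enol-ether carbon bonds to the electrophilic C6 of the pyrone and the oxygen-bearing carbon to C3, so that bromine ends on the carbon that will carry the linker. The quaternary C4a and the carbinol C8a arise cis because the dienophile is a cyclic enol ether, which fixes the oxygen cis to the side-chain carbons as the target demands. Their absolute sense is controlled by the acetal carbon of 3, whose pseudoaxial ethoxy group shields one face of the enol ether, so that the pyrone should add anti to it; endo and exo adducts converge once the CO2 bridge is gone. The step therefore needs only regio- and facial selectivity, the first secured by the polarization of the bromopyrone and the second by the temporary acetal stereocentre.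

Step 3
Reactants: 6 (2S,4aS,8aR)-6-bromo-2-ethoxy-4a-methyl-3,4,4a,8a-tetrahydro-2H-chromene
Product: 7 (2S,4aS,8aR)-6-bromo-2-ethoxy-4a-methyl-3,4,4a,7,8,8a-hexahydro-2H-chromene
Conditions: 2-nitrobenzenesulfonylhydrazide (3 equiv), Et3N, CH2Cl2, rt
Reagents that add atoms: none
Why: Diimide reduction, in which syn transfer of H2 to the unhindered cis-disubstituted C7=C8 bond should be much faster than to the trisubstituted, bromine-bearing C5=C6 bond, while C–Br and the acetal are left untouched and no stereocentre is formed.

Step 4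
Reactants: 7 (2S,4aS,8aR)-6-bromo-2-ethoxy-4a-methyl-3,4,4a,7,8,8a-hexahydro-2H-chromene
Product: 8 lactol (4aS,8aR)-6-bromo-4a-methyl-3,4,4a,7,8,8a-hexahydro-2H-chromen-2-ol (both anomers)
Conditions: 1 M aq HCl, THF, rt
Reagents that add atoms: water, O
Why: Acid-catalysed acetal hydrolysis through the oxocarbenium ion, which erases the temporary acetal stereocentre on purpose while the quaternary C4a and the non-activated C8a cannot epimerize.

Step 5
Reactants: 8 lactol (4aS,8aR)-6-bromo-4a-methyl-3,4,4a,7,8,8a-hexahydro-2H-chromen-2-ol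
Product: 10 (1R,2S)-4-bromo-2-methyl-2-(4-methylpent-3-en-1-yl)cyclohex-3-en-1-ol, via open hydroxy aldehyde 9 (not isolated)
Conditions: i-PrPPh3I (3 equiv), n-BuLi (2.9 equiv), THF, 0 °C; then 8, 0 °C to rt
Reagents that add atoms: isopropyltriphenylphosphonium iodide, CC(C)[P+](c1ccccc1)(c1ccccc1)c1ccccc1.[I-]
Why: Wittig olefination of the open hydroxy-aldehyde tautomer by the non-stabilized ylide (the first equivalent acts as base), which opens the temporary pyran ring for good and, because the new alkene terminus is symmetrical, raises no question of geometry.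

Step 6
Reactants: 10 (1R,2S)-4-bromo-2-methyl-2-(4-methylpent-3-en-1-yl)cyclohex-3-en-1-ol
Product: 11 (1R,2S)-4-bromo-2-{2-[(2R)-3,3-dimethyloxiran-2-yl]ethyl}-2-methylcyclohex-3-en-1-ol
Conditions: D-fructose-derived ketone (1,2:4,5-di-O-isopropylidene-β-D-erythro-2,3-hexodiulo-2,6-pyranose, 30 mol %), Oxone (2KHSO5·KHSO4·K2SO4), K2CO3, Bu4NHSO4, aq Na2B4O7 buffer, MeCN/CH2(OMe)2, 0 °C
Reagents that add atoms: potassium peroxymonosulfate (KHSO5), [K+].[O-]S(=O)(=O)OO
Why: Shi epoxidation, in which the chiral dioxirane should attack the electron-rich trisubstituted side-chain alkene through a spiro transition state to give the R epoxide, while the bromoalkene is electronically deactivated and shielded by the quaternary carbon.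

Step 7
Reactants: 11 (1R,2S)-4-bromo-2-{2-[(2R)-3,3-dimethyloxiran-2-yl]ethyl}-2-methylcyclohex-3-en-1-ol; 12 distannane ((E)-1,2-bis(tributylstannyl)ethene, 3 equiv)
Product: 13 (1R,2S)-2-{2-[(2R)-3,3-dimethyloxiran-2-yl]ethyl}-2-methyl-4-[(E)-2-(tributylstannyl)ethenyl]cyclohex-3-en-1-ol
Conditions: Pd(PPh3)4 (5 mol %), CuI (10 mol %), CsF (2 equiv), DMF, 50 °C
Reagents that add atoms: none
Why: Stille coupling at the C–Br bond with retention of the E geometry of the distannylethene, where the excess of 12 should stop the reaction after one tin group has been exchanged and the neutral medium spares the epoxy alcohol.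

Step 8
Reactants: 13 (1R,2S)-2-{2-[(2R)-3,3-dimethyloxiran-2-yl]ethyl}-2-methyl-4-[(E)-2-(tributylstannyl)ethenyl]cyclohex-3-en-1-ol (two molecules)
Product: 14 CNP0229121.4, 4,4'-[(1E,3E)-buta-1,3-diene-1,4-diyl]bis{(1R,2S)-2-[2-((2R)-3,3-dimethyloxiran-2-yl)ethyl]-2-methylcyclohex-3-en-1-ol}
Conditions: CuCl (3 equiv), DMF, rt, dark
Reagents that add atoms: none
Why: Copper-mediated oxidative homocoupling of an alkenylstannane (tin-to-copper transmetalation, then reductive dimerization of the alkenylcopper) should join the two identical halves at the central sp2–sp2 bond with retention of both E double bonds under neutral conditions.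

**Compound list**
1 | methacrolein (2-methylprop-2-enal) | CC(=C)C=O | starting material
2 | ethyl vinyl ether | C=COCC | starting material
3 | (2S)-2-ethoxy-5-methyl-3,4-dihydro-2H-pyran | CCO[C@@H]1CCC(C)=CO1 | intermediate
4 | 5-bromo-2H-pyran-2-one | O=C1C=CC(Br)=CO1 | starting material
5 | bridged lactone cycloadduct: 7-bromo-2-oxabicyclo[2.2.2]oct-7-en-3-one cis-fused across C5–C6 to the (2S)-2-ethoxytetrahydropyran (pyran oxygen on C5, methyl on C6, pyran ring syn to C7=C8, ethoxy anti to the bicycle; the exo isomer gives the same diene) | BrC1=C[C@@H]2C(=O)O[C@H]1[C@]3(C)CC[C@@H](OCC)O[C@H]23 | intermediate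
6 | (2S,4aS,8aR)-6-bromo-2-ethoxy-4a-methyl-3,4,4a,8a-tetrahydro-2H-chromene (cis-fused; ethoxy cis to 4a-methyl and 8a-H) | BrC1=C[C@]2(C)CC[C@@H](OCC)O[C@@H]2C=C1 | intermediate
7 | (2S,4aS,8aR)-6-bromo-2-ethoxy-4a-methyl-3,4,4a,7,8,8a-hexahydro-2H-chromene | BrC1=C[C@]2(C)CC[C@@H](OCC)O[C@@H]2CC1 | intermediate
8 | (4aS,8aR)-6-bromo-4a-methyl-3,4,4a,7,8,8a-hexahydro-2H-chromen-2-ol (lactol, both anomers) | BrC1=C[C@]2(C)CCC(O)O[C@@H]2CC1 | intermediate
9 | 3-[(1S,6R)-3-bromo-6-hydroxy-1-methylcyclohex-2-en-1-yl]propanal (open form of 8) | BrC1=C[C@](C)(CCC=O)[C@H](O)CC1 | intermediate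
10 | (1R,2S)-4-bromo-2-methyl-2-(4-methylpent-3-en-1-yl)cyclohex-3-en-1-ol | BrC1=C[C@](C)(CCC=C(C)C)[C@H](O)CC1 | intermediate
11 | (1R,2S)-4-bromo-2-{2-[(2R)-3,3-dimethyloxiran-2-yl]ethyl}-2-methylcyclohex-3-en-1-ol | BrC1=C[C@](C)(CC[C@H]2OC2(C)C)[C@H](O)CC1 | intermediate
12 | (E)-1,2-bis(tributylstannyl)ethene | CCCC[Sn](CCCC)(CCCC)/C=C/[Sn](CCCC)(CCCC)CCCC | starting material
13 | (1R,2S)-2-{2-[(2R)-3,3-dimethyloxiran-2-yl]ethyl}-2-methyl-4-[(E)-2-(tributylstannyl)ethenyl]cyclohex-3-en-1-ol | CCCC[Sn](CCCC)(CCCC)/C=C/C1=C[C@](C)(CC[C@H]2OC2(C)C)[C@H](O)CC1 | intermediate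
14 | CNP0229121.4 | CC1(C)O[C@@H]1CC[C@@]1(C)C=C(/C=C/C=C/C2=C[C@](C)(CC[C@H]3OC3(C)C)[C@H](O)CC2)CC[C@H]1O | target

Total step count: 8. Longest linear sequence: 8 steps (1 and 2 to 14).

**Steps most likely to fail**

Step 2. Bond formation at the fully substituted enol-ether carbon may be slow, and the heat then needed may erode the facial discrimination by the acetal or start hydrogen shifts in the cyclohexadiene. Fallback: setting out from 3, the more electron-poor 3,5-dibromo-2H-pyran-2-one should add below 100 °C (toluene, 85 °C), where the facial bias is larger, to give the isolable dibromo cycloadduct F1. Radical reduction (Bu3SnH, 1.05 equiv, AIBN, benzene, 80 °C) should remove only the bridgehead bromine next to the lactone carbonyl and give 5, which on thermolysis (o-xylene, 145 °C) comes back to the route at 6.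

Step 1. An enal without a β-substituent may be discriminated poorly by the chiral Lewis acid, and methacrolein may polymerize, so the acetal may form with insufficient enantiomeric purity. Fallback: setting out from 1, a thermal hetero-Diels–Alder reaction (neat, 170 °C, hydroquinone) with (−)-menthyl vinyl ether F2 (from (−)-menthol and vinyl acetate, [IrCl(cod)]2 with cod = cycloocta-1,5-diene, Na2CO3, toluene, 100 °C) would give both acetal epimers. Chromatography should deliver (2S)-5-methyl-2-menthyloxy-3,4-dihydro-2H-pyran F3. F3 replaces 3 under the conditions of steps 2 and 3 (menthyloxy bridged lactone F4, menthyloxy diene F5, menthyloxy hexahydrochromene F6). The hydrolysis of step 4 then releases menthol and comes back to the route at 8.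

Step 8. Transfer of the dienyl group from tributyltin to copper may be slow, so that protodestannylation and degradation or isomerization of the polyene compete with dimerization. Fallback: setting out from 13, one half is converted by iododestannylation (I2, NaHCO3, CH2Cl2, 0 °C) into the dienyl iodide F7. F7 is joined to the second half of 13 by a Stille cross-coupling (Pd2(dba)3, AsPh3, DMF, rt), which comes back to the route at 14.

**Further compounds**
F1 | step 2 | 4,7-dibromo analogue of 5 (second bromine on the bridgehead carbon next to the lactone carbonyl) | BrC1=C[C@]2(Br)C(=O)O[C@H]1[C@]3(C)CC[C@@H](OCC)O[C@H]23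
F2 | step 1 | (1R,2S,5R)-2-isopropyl-5-methylcyclohexyl vinyl ether ((−)-menthyl vinyl ether) | C=CO[C@@H]1C[C@H](C)CC[C@H]1C(C)C
F3 | step 1 | (2S)-5-methyl-2-{[(1R,2S,5R)-2-isopropyl-5-methylcyclohexyl]oxy}-3,4-dihydro-2H-pyran | CC(C)[C@@H]1CC[C@@H](C)C[C@H]1O[C@@H]2CCC(C)=CO2
F4 | step 1 | menthyloxy analogue of bridged lactone 5 | BrC1=C[C@@H]2C(=O)O[C@H]1[C@]3(C)CC[C@@H](O[C@@H]4C[C@H](C)CC[C@H]4C(C)C)O[C@H]23
F5 | step 1 | menthyloxy analogue of diene 6 | BrC1=C[C@]2(C)CC[C@@H](O[C@@H]3C[C@H](C)CC[C@H]3C(C)C)O[C@@H]2C=C1
F6 | step 1 | menthyloxy analogue of 7 | BrC1=C[C@]2(C)CC[C@@H](O[C@@H]3C[C@H](C)CC[C@H]3C(C)C)O[C@@H]2CC1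
F7 | step 8 | (1R,2S)-2-{2-[(2R)-3,3-dimethyloxiran-2-yl]ethyl}-4-[(E)-2-iodoethenyl]-2-methylcyclohex-3-en-1-ol | I/C=C/C1=C[C@](C)(CC[C@H]2OC2(C)C)[C@H](O)CC1
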